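The numbers in the tables come from a simulation for an exercise; scatter was added.

The trap is to carry the violet reading of 68.6% at 1.00 min over to a flask with half the substrate: homo loss per open intermediate goes with c(open intermediate), so that reading belongs to the violet charge.

- violet: substrate 1 M; partner 0.90 equiv; capture agent 10 mM; run made earlier
- flask: substrate 0.50 M; partner 0.900 equiv; capture agent 10.0 mM; time 50 min

violet run (percent of the substrate charged)

| time / min | open intermediate / % | target / % |
|---|---|---|
| 0.333 | 52.2 | 1.0 |
| 1.00 | 68.6 | 7.7 |
| 2.00 | 54.7 | 11.1 |
| 2.50 | 48.6 | 12.4 |
| 4.00 | 36.7 | 12.9 |
| 5.00 | 30.1 | 12.5 |

(standard deviation of a reading: 0.5 percentage points)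

* the best time, 50 min at the latest, for open intermediate
* the amount of open intermediate, in percent of the substrate charged, at that time

From 2.50 min to 5.00 min of the violet run, target moves from 12.4% to 12.5%, less than the scatter of 0.5 percentage points, so the step to target counts as finished there. The reciprocal of c(open intermediate) then climbs by 0.506 L mol⁻¹ min⁻¹, the tail constant, the second-order rate constant of the homo step counted per open intermediate lost.

But substrate might still feed that tail. The first violet reading, open intermediate plus target, gives an opening constant k of 2.28 min⁻¹, an estimate with homo product left out of the sum. That constant leaves 0.335% unopened at 2.50 min, less than the scatter.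

By 1.00 min the violet run, reckoned with that constant, has lost about 21 points of what opened. Halving that loss for this flask leaves 79.2%. Making meets homo loss where k·exp(−k·t) equals the tail constant times the charge times that fraction squared, near 1.17 min. The objection is that target still draws then, so the true peak comes somewhat earlier.

The forecast, lower than this reckoning, gives 77% (73% to 81%) at 1.15 min (0.95 min to 1.45 min), holding that “both homo-coupling and target loss per unit of open intermediate are therefore halved”.

The flask gives 78.0% at 1.08 min, inside both ranges.

    substrate → open intermediate (k = 0.0399 s⁻¹)
    partner → second intermediate (k = 0.0991 s⁻¹)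
    open intermediate + second intermediate → target (k = 0.00504 L mol⁻¹ s⁻¹)
    2 open intermediate → homo product (k = 0.00383 L mol⁻¹ s⁻¹)
    second intermediate → decomposed reagent (k = 0.0169 s⁻¹)
    open intermediate + capture agent → trapped intermediate (k = 0.00245 L mol⁻¹ s⁻¹)

At 0.289 min in the flask, second intermediate has a half-life of 0.68 min by decomposition, shorter than the 9.4 min by the making of target, and at 50.0 min target stands at 7.86% beside 83.2% homo product. Carried from 47.2% at 5.00 min, the tail constant puts open intermediate at 7.41% by 50.0 min, and the flask holds 7.86%. In the neighbour flask with 2.0 M of substrate, the reciprocal of the charge is far smaller than the tail constant times the time, so the reciprocal of that product, taken as a share of the charge, gives 1.98%, and that flask holds 2.11% at 50.0 min.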